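The route rests on forming the O1–C5 and C6–C7 bonds across one alkyne. The target's tetronic acid ring (O1, C2, C3, C4, C5) carries its exocyclic C5=C6 bond in the E form (C7 cis to C4) next to the lone stereocentre C7. Anti-oxypalladation of a cis-enynoic acid, followed by enantioselective insertion of (E)-but-2-enal, is planned to close the ring, fix that geometry and set C7 in one operation. The precursor is (E)-3-(methoxymethoxy)-2-methylpent-2-en-4-ynoic acid, whose enol ether holds the carboxyl beside a terminal alkyne. The resulting C9 aldehyde is methylenated and joined by hydroboration–Suzuki coupling to a furyl C11–C18 alkenyl iodide; oxidation and deprotection finish.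

Key step: step 6

Numbering: ring O1, C2 (C=O), C3 (Me), C4 (OH), C5; chain C6 (ylidene CH), C7 (stereocentre) to C18 (ketone carbon).
Assumption: the (S)-configured pyridine–oxazoline is taken to give the 7S aldehyde; if the insertion shows the opposite sense, the (R)-ligand is used.
Remark: the furyl carbinol carbon C18 is made racemic, carried as an epimer mixture and becomes the ketone in step 17.

Step 1
Reactants: 1 propanoyl chloride; 2 2-(trimethylsilyl)ethanol
Product: 3 2-(trimethylsilyl)ethyl propanoate
Conditions: Et3N, DMAP (cat.), CH2Cl2, 0 °C → rt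
Reagents that add atoms: none
Why: DMAP-catalysed acylation of the alcohol by the acid chloride gives an ester that fluoride can cleave later, so the enynoate never has to meet hydroxide.

Step 2
Reactants: 3 2-(trimethylsilyl)ethyl propanoate; 4 3-(trimethylsilyl)prop-2-ynal
Product: 6 2-(trimethylsilyl)ethyl 3-hydroxy-2-methyl-5-(trimethylsilyl)pent-4-ynoate (diastereomer mixture), via lithium enolate 5 (not isolated)
Conditions: LiN(i-Pr)2, THF, −78 °C; then 4, −78 °C; AcOH quench
Reagents that add atoms: none
Why: lithium enolate aldol addition to the non-enolisable ynal is fast and 1,2-selective at −78 °C, and both new stereocentres are erased in steps 3 and 4.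

Step 3
Reactants: 6 2-(trimethylsilyl)ethyl 3-hydroxy-2-methyl-5-(trimethylsilyl)pent-4-ynoate
Product: 7 2-(trimethylsilyl)ethyl 2-methyl-3-oxo-5-(trimethylsilyl)pent-4-ynoate
Conditions: Dess–Martin periodinane, CH2Cl2, 0 °C → rt
Reagents that add atoms: none
Why: Dess–Martin oxidation of the propargylic alcohol gives the ynone β-keto ester under neutral conditions that leave both silyl groups in place.

Step 4
Reactants: 7 2-(trimethylsilyl)ethyl 2-methyl-3-oxo-5-(trimethylsilyl)pent-4-ynoate
Product: 9 2-(trimethylsilyl)ethyl (2E)-3-(methoxymethoxy)-2-methyl-5-(trimethylsilyl)pent-2-en-4-ynoate, via sodium enolate 8 (not isolated)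
Conditions: NaH, THF–DMPU (4:1), 0 °C; then MOMCl, 0 °C → rt
Reagents that add atoms: chloromethyl methyl ether (MOMCl), COCCl
Why: O-alkylation of the β-keto ester enolate by a hard electrophile; in a dipolar aprotic medium the solvent-separated enolate prefers the extended form with oxygen anti to the ester, so the E enol ether (carboxyl cis to the alkyne) is expected and any Z isomer is removed by chromatography.

Step 5
Reactants: 9 2-(trimethylsilyl)ethyl (2E)-3-(methoxymethoxy)-2-methyl-5-(trimethylsilyl)pent-2-en-4-ynoate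
Product: 10 (2E)-3-(methoxymethoxy)-2-methylpent-2-en-4-ynoic acid
Conditions: Bu4NF (3 equiv), THF, 0 °C → rt; cold 0.5 M HCl to pH 3
Reagents that add atoms: none
Why: fluoride-induced fragmentation of the 2-(trimethylsilyl)ethyl ester and protodesilylation of the alkynylsilane occur in one pot without hydroxide, which spares the push–pull enynoate and the MOM enol ether.

Step 6
Reactants: 10 (2E)-3-(methoxymethoxy)-2-methylpent-2-en-4-ynoic acid; 11 (2E)-but-2-enal
Product: 12 (3S)-4-[(2E)-3-(methoxymethoxy)-4-methyl-5-oxofuran-2(5H)-ylidene]-3-methylbutanal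
Conditions: Pd(OCOCF3)2 (10 mol %), (S)-4-tert-butyl-2-(pyridin-2-yl)-4,5-dihydrooxazole (12 mol %), 11 (5 equiv), ClCH2CH2Cl, 40 °C, slow addition of 10
Reagents that add atoms: none
Why: Proposed new method: nitrogen-ligated cationic divalent palladium coordinates the terminal alkyne of 10, the carboxyl held cis by the C3=C4 enol ether adds to C5 from the face opposite the metal (anti-oxypalladation, the usual course of carboxylate addition to alkynes on divalent palladium), and the C6 alkenylpalladium, trans to O1, inserts the C=C bond of 11 with retention before the palladium enolate is protonated by the proton released on lactonisation, so no oxidant is needed. Nearest precedents in type are the tandem lactonisation of alkynoic acids and 1,4-addition to unsubstituted enals or enones under halide-modified divalent palladium (achiral products), and the enantioselective 1,4-addition of aryl groups from boron to β-substituted cyclic enones on pyridine–oxazoline-ligated divalent palladium. The butenolide ring closes in the 5-exo-dig mode through the O1–C5 bond, which attack at the internal carbon of a terminal alkyne favours over 6-endo closure to a pyranone. The C7 configuration is controlled by the ligand, whose tert-butyl group is expected to shield one enantioface of the palladium-bound enal during migratory insertion. The step needs E geometry at C5=C6, secured by anti addition plus stereoretentive insertion, and protonolysis instead of β-hydride elimination, which the bidentate nitrogen ligand favours; halide is left out because bromide-ligated palladium would open a racemic pathway. Slow addition of 10 and excess 11 are meant to let insertion outrun protodepalladation of the alkenylpalladium.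

Step 7
Reactants: 12 (3S)-4-[(2E)-3-(methoxymethoxy)-4-methyl-5-oxofuran-2(5H)-ylidene]-3-methylbutanal
Product: 13 (5E)-4-(methoxymethoxy)-3-methyl-5-[(2S)-2-methylpent-4-en-1-ylidene]furan-2(5H)-one
Conditions: Ph3PCH3Br (1.3 equiv), KN(SiMe3)2 (1.2 equiv), THF, 0 °C; then 12, −78 → 0 °C
Reagents that add atoms: methyltriphenylphosphonium bromide, C[P+](c1ccccc1)(c1ccccc1)c1ccccc1.[Br-]
Why: Wittig methylenation with a slight deficiency of base converts the aldehyde at low temperature faster than the ylide can attack the deactivated lactone, and C7 (β to the aldehyde) is not touched by enolisation.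

Step 8
Reactants: 14 pent-3-yn-1-ol
Product: 15 5-iodopent-2-yne
Conditions: I2, PPh3, imidazole, CH2Cl2, 0 °C → rt
Reagents that add atoms: iodine, II
Why: Appel-type iodination replaces the primary hydroxyl by SN2 displacement of the oxyphosphonium and leaves the internal alkyne untouched.

Step 9
Reactants: 16 furan-3-carbaldehyde; 17 3-bromoprop-1-yne
Product: 19 1-(furan-3-yl)but-3-yn-1-ol (racemic), via allenylzinc bromide 18 (not isolated)
Conditions: Zn dust, THF/sat. aq. NH4Cl, 0 °C → rt
Reagents that add atoms: none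
Why: Barbier propargylation through the allenylzinc species (SE2′ addition) gives the homopropargylic alcohol; the carbinol centre is racemic and is oxidised later.

Step 10
Reactants: 19 1-(furan-3-yl)but-3-yn-1-ol
Product: 20 tert-butyl{[1-(furan-3-yl)but-3-yn-1-yl]oxy}dimethylsilane
Conditions: TBSCl, imidazole, DMF, rt
Reagents that add atoms: tert-butyldimethylsilyl chloride (TBSCl), CC(C)(C)[Si](C)(C)Cl
Why: standard silylation protects the carbinol for the organometallic steps and prevents alkoxide-directed hydrozirconation with the wrong regiochemistry.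

Step 11
Reactants: 20 tert-butyl{[1-(furan-3-yl)but-3-yn-1-yl]oxy}dimethylsilane
Product: 22 tert-butyl{[1-(furan-3-yl)pent-3-yn-1-yl]oxy}dimethylsilane, via lithium acetylide 21 (not isolated)
Conditions: n-BuLi, THF, −78 °C; then MeI, DMPU, −78 °C → rt
Reagents that add atoms: iodomethane (MeI), CI
Why: the alkyne C–H is far more acidic than the furan C–H, so n-BuLi forms the acetylide selectively and acetylide alkylation installs the methyl group.

Step 12
Reactants: 22 tert-butyl{[1-(furan-3-yl)pent-3-yn-1-yl]oxy}dimethylsilane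
Product: 24 tert-butyl{[(3E)-1-(furan-3-yl)-4-iodopent-3-en-1-yl]oxy}dimethylsilane, via alkenylzirconocene chloride 23 (not isolated)
Conditions: Cp2Zr(H)Cl (2 equiv), THF, 50 °C; then I2, THF, 0 °C
Reagents that add atoms: iodine, II
Why: syn-hydrozirconation of the 2-alkyne with excess reagent under equilibrating conditions places zirconium on the less hindered methyl-bearing carbon, and iodinolysis with retention gives the E 2-iodoalkene.

Step 13
Reactants: 15 5-iodopent-2-yne; 24 tert-butyl{[(3E)-1-(furan-3-yl)-4-iodopent-3-en-1-yl]oxy}dimethylsilane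
Product: 26 tert-butyl{[(3E)-1-(furan-3-yl)-4-methylnon-3-en-7-yn-1-yl]oxy}dimethylsilane, via pent-3-ynylzinc iodide 25 (not isolated)
Conditions: 15, Zn dust, LiCl, THF, 40 °C; then 24, PdCl2(dppf) (5 mol %), THF, 50 °C
Reagents that add atoms: none
Why: zinc insertion into the primary iodide and Negishi sp3–sp2 coupling with retention at the alkenyl iodide form C14–C15 and fix the E geometry of C15=C16.

Step 14
Reactants: 26 tert-butyl{[(3E)-1-(furan-3-yl)-4-methylnon-3-en-7-yn-1-yl]oxy}dimethylsilane
Product: 28 tert-butyl{[(3E,7E)-1-(furan-3-yl)-8-iodo-4-methylnona-3,7-dien-1-yl]oxy}dimethylsilane, via alkenylzirconocene chloride 27 (not isolated)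
Conditions: Cp2Zr(H)Cl (2 equiv), THF, 50 °C; then I2, THF, 0 °C
Reagents that add atoms: iodine, II
Why: hydrozirconation–iodination as in step 12 converts the methyl alkyne into the E 2-iodoalkene, while the trisubstituted alkene reacts too slowly to interfere.

Step 15
Reactants: 13 (5E)-4-(methoxymethoxy)-3-methyl-5-[(2S)-2-methylpent-4-en-1-ylidene]furan-2(5H)-one; 28 tert-butyl{[(3E,7E)-1-(furan-3-yl)-8-iodo-4-methylnona-3,7-dien-1-yl]oxy}dimethylsilane
Product: 30 (5E)-5-[(2S,6E,10E)-13-{[tert-butyl(dimethyl)silyl]oxy}-13-(furan-3-yl)-2,6,10-trimethyltrideca-6,10-dien-1-ylidene]-4-(methoxymethoxy)-3-methylfuran-2(5H)-one (C13 epimers), via B-alkyl-9-BBN borane 29 (not isolated)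
Conditions: 9-BBN, THF, 0 °C → rt; then 28, PdCl2(dppf) (5 mol %), AsPh3, aq. K3PO4, DMF, rt
Reagents that add atoms: none
Why: 9-BBN hydroborates only the monosubstituted C9=C10 alkene (anti-Markovnikov), and B-alkyl Suzuki–Miyaura coupling under mild phosphate base forms C10–C11 with retention of the E iodide geometry.

Step 16
Reactants: 30 (5E)-5-[(2S,6E,10E)-13-{[tert-butyl(dimethyl)silyl]oxy}-13-(furan-3-yl)-2,6,10-trimethyltrideca-6,10-dien-1-ylidene]-4-(methoxymethoxy)-3-methylfuran-2(5H)-one
Product: 31 (5E)-5-[(2S,6E,10E)-13-(furan-3-yl)-13-hydroxy-2,6,10-trimethyltrideca-6,10-dien-1-ylidene]-4-(methoxymethoxy)-3-methylfuran-2(5H)-one (C13 epimers)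
Conditions: Bu4NF, AcOH (1:1), THF, 0 °C → rt
Reagents that add atoms: none
Why: buffered fluoride desilylation frees the carbinol without acid, which the ionisable furyl carbinol would not tolerate, and without opening the enol lactone.

Step 17
Reactants: 31 (5E)-5-[(2S,6E,10E)-13-(furan-3-yl)-13-hydroxy-2,6,10-trimethyltrideca-6,10-dien-1-ylidene]-4-(methoxymethoxy)-3-methylfuran-2(5H)-one
Product: 32 (5E)-5-[(2S,6E,10E)-13-(furan-3-yl)-2,6,10-trimethyl-13-oxotrideca-6,10-dien-1-ylidene]-4-(methoxymethoxy)-3-methylfuran-2(5H)-one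
Conditions: Dess–Martin periodinane, NaHCO3, CH2Cl2, 0 °C
Reagents that add atoms: none
Why: buffered Dess–Martin oxidation gives the β,γ-unsaturated furyl ketone under neutral conditions that should not move C15=C16 into conjugation, and the tetronic acid is still masked.

Step 18
Reactants: 32 (5E)-5-[(2S,6E,10E)-13-(furan-3-yl)-2,6,10-trimethyl-13-oxotrideca-6,10-dien-1-ylidene]-4-(methoxymethoxy)-3-methylfuran-2(5H)-one
Product: 33 (5E)-5-[(2S,6E,10E)-13-(furan-3-yl)-2,6,10-trimethyl-13-oxotrideca-6,10-dien-1-ylidene]-4-hydroxy-3-methylfuran-2(5H)-one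
Conditions: 2 M HCl, THF, 0 °C → rt
Reagents that add atoms: none
Why: acetal hydrolysis of the MOM group, a vinylogous acyl acetal with the tetronate as a good leaving group, should proceed in dilute acid too mild to isomerise the ketone or protonate the trisubstituted alkenes.

Compound list
1 | propanoyl chloride | CCC(=O)Cl | starting material
2 | 2-(trimethylsilyl)ethanol | C[Si](C)(C)CCO | starting material
3 | 2-(trimethylsilyl)ethyl propanoate | CCC(=O)OCC[Si](C)(C)C | intermediate
4 | 3-(trimethylsilyl)prop-2-ynal | C[Si](C)(C)C#CC=O | starting material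
5 | lithium enolate of 3 (lithium 1-[2-(trimethylsilyl)ethoxy]prop-1-en-1-olate) | [Li+].CC=C([O-])OCC[Si](C)(C)C | intermediate
6 | 2-(trimethylsilyl)ethyl 3-hydroxy-2-methyl-5-(trimethylsilyl)pent-4-ynoate (diastereomer mixture, racemic) | CC(C(O)C#C[Si](C)(C)C)C(=O)OCC[Si](C)(C)C | intermediate
7 | 2-(trimethylsilyl)ethyl 2-methyl-3-oxo-5-(trimethylsilyl)pent-4-ynoate (racemic) | CC(C(=O)C#C[Si](C)(C)C)C(=O)OCC[Si](C)(C)C | intermediate
8 | sodium enolate of 7 in the extended E form (enolate oxygen trans to the ester) | [Na+].C[Si](C)(C)CCOC(=O)/C(C)=C(/[O-])C#C[Si](C)(C)C | intermediate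
9 | 2-(trimethylsilyl)ethyl (2E)-3-(methoxymethoxy)-2-methyl-5-(trimethylsilyl)pent-2-en-4-ynoate | C[Si](C)(C)CCOC(=O)/C(C)=C(/OCOC)C#C[Si](C)(C)C | intermediate
10 | (2E)-3-(methoxymethoxy)-2-methylpent-2-en-4-ynoic acid | OC(=O)/C(C)=C(/OCOC)C#C | intermediate
11 | (2E)-but-2-enal | C/C=C/C=O | starting material
12 | (3S)-4-[(2E)-3-(methoxymethoxy)-4-methyl-5-oxofuran-2(5H)-ylidene]-3-methylbutanal | CC1=C(OCOC)/C(=C\[C@@H](C)CC=O)OC1=O | intermediate
13 | (5E)-4-(methoxymethoxy)-3-methyl-5-[(2S)-2-methylpent-4-en-1-ylidene]furan-2(5H)-one | CC1=C(OCOC)/C(=C\[C@@H](C)CC=C)OC1=O | intermediate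
14 | pent-3-yn-1-ol | CC#CCCO | starting material
15 | 5-iodopent-2-yne | CC#CCCI | intermediate
16 | furan-3-carbaldehyde | O=Cc1ccoc1 | starting material
17 | 3-bromoprop-1-yne | C#CCBr | starting material
18 | propa-1,2-dien-1-ylzinc bromide (allenylzinc bromide) | C=C=C[Zn]Br | intermediate
19 | 1-(furan-3-yl)but-3-yn-1-ol (racemic) | C#CCC(O)c1ccoc1 | intermediate
20 | tert-butyl{[1-(furan-3-yl)but-3-yn-1-yl]oxy}dimethylsilane (racemic) | C#CCC(O[Si](C)(C)C(C)(C)C)c1ccoc1 | intermediate
21 | lithium acetylide of 20 | [Li]C#CCC(O[Si](C)(C)C(C)(C)C)c1ccoc1 | intermediate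
22 | tert-butyl{[1-(furan-3-yl)pent-3-yn-1-yl]oxy}dimethylsilane (racemic) | CC#CCC(O[Si](C)(C)C(C)(C)C)c1ccoc1 | intermediate
23 | chloro{(2E)-5-{[tert-butyl(dimethyl)silyl]oxy}-5-(furan-3-yl)pent-2-en-2-yl}bis(cyclopentadienyl)zirconium | C/C(=C\CC(O[Si](C)(C)C(C)(C)C)c1ccoc1)[Zr](Cl)(C1C=CC=C1)C1C=CC=C1 | intermediate
24 | tert-butyl{[(3E)-1-(furan-3-yl)-4-iodopent-3-en-1-yl]oxy}dimethylsilane (racemic) | C/C(I)=C\CC(O[Si](C)(C)C(C)(C)C)c1ccoc1 | intermediate
25 | pent-3-yn-1-ylzinc iodide | CC#CCC[Zn]I | intermediate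
26 | tert-butyl{[(3E)-1-(furan-3-yl)-4-methylnon-3-en-7-yn-1-yl]oxy}dimethylsilane (racemic) | CC#CCC/C(C)=C/CC(O[Si](C)(C)C(C)(C)C)c1ccoc1 | intermediate
27 | chloro{(2E,6E)-9-{[tert-butyl(dimethyl)silyl]oxy}-9-(furan-3-yl)-6-methylnona-2,6-dien-2-yl}bis(cyclopentadienyl)zirconium | C/C(=C\CC/C(C)=C/CC(O[Si](C)(C)C(C)(C)C)c1ccoc1)[Zr](Cl)(C1C=CC=C1)C1C=CC=C1 | intermediate
28 | tert-butyl{[(3E,7E)-1-(furan-3-yl)-8-iodo-4-methylnona-3,7-dien-1-yl]oxy}dimethylsilane (racemic) | C/C(I)=C\CC/C(C)=C/CC(O[Si](C)(C)C(C)(C)C)c1ccoc1 | intermediate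
29 | (5E)-5-[(2S)-5-(9-borabicyclo[3.3.1]nonan-9-yl)-2-methylpentylidene]-4-(methoxymethoxy)-3-methylfuran-2(5H)-one | CC1=C(OCOC)/C(=C\[C@@H](C)CCCB2C3CCCC2CCC3)OC1=O | intermediate
30 | (5E)-5-[(2S,6E,10E)-13-{[tert-butyl(dimethyl)silyl]oxy}-13-(furan-3-yl)-2,6,10-trimethyltrideca-6,10-dien-1-ylidene]-4-(methoxymethoxy)-3-methylfuran-2(5H)-one (C13 epimers) | CC1=C(OCOC)/C(=C\[C@@H](C)CCC/C(C)=C/CC/C(C)=C/CC(O[Si](C)(C)C(C)(C)C)c2ccoc2)OC1=O | intermediate
31 | (5E)-5-[(2S,6E,10E)-13-(furan-3-yl)-13-hydroxy-2,6,10-trimethyltrideca-6,10-dien-1-ylidene]-4-(methoxymethoxy)-3-methylfuran-2(5H)-one (C13 epimers) | CC1=C(OCOC)/C(=C\[C@@H](C)CCC/C(C)=C/CC/C(C)=C/CC(O)c2ccoc2)OC1=O | intermediate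
32 | (5E)-5-[(2S,6E,10E)-13-(furan-3-yl)-2,6,10-trimethyl-13-oxotrideca-6,10-dien-1-ylidene]-4-(methoxymethoxy)-3-methylfuran-2(5H)-one | CC1=C(OCOC)/C(=C\[C@@H](C)CCC/C(C)=C/CC/C(C)=C/CC(=O)c2ccoc2)OC1=O | intermediate
33 | (5E)-5-[(2S,6E,10E)-13-(furan-3-yl)-2,6,10-trimethyl-13-oxotrideca-6,10-dien-1-ylidene]-4-hydroxy-3-methylfuran-2(5H)-one | CC1=C(O)/C(=C\[C@@H](C)CCC/C(C)=C/CC/C(C)=C/CC(=O)c2ccoc2)OC1=O | target

Total step count: 18. Longest linear sequence: 11 (steps 1–7, then 15–18); the iodide branch (steps 9–14) joins at step 15, and step 8 feeds step 13.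

Steps most likely to fail

Step 6 (Proposed new method). The alkenylpalladium may be protonated before it inserts the β-substituted enal, giving simple cycloisomerisation, or the insertion may proceed with poor facial selectivity. The fallback uses known chemistry, sets out from 10 and returns at 12. Copper-free cyclisation–coupling on zerovalent palladium (Pd(PPh3)4, K2CO3, MeCN) would join 10 to ethyl (2Z)-3-iodobut-2-enoate F1, itself made from ethyl but-2-ynoate with NaI in AcOH. The alkenylpalladium iodide activates the alkyne, the carboxylate attacks anti and reductive elimination places the new carbon trans to O1. This would give ethyl (2Z)-4-[(2E)-3-(methoxymethoxy)-4-methyl-5-oxofuran-2(5H)-ylidene]-3-methylbut-2-enoate F2. Copper hydride-catalysed asymmetric 1,4-reduction (Cu(OAc)2, Tol-BINAP of the enantiomer that gives 3S, poly(methylhydrosiloxane), t-BuOH, toluene) would then set C7 in ethyl (3S)-4-[(2E)-3-(methoxymethoxy)-4-methyl-5-oxofuran-2(5H)-ylidene]-3-methylbutanoate F3. Reduction with i-Bu2AlH at −78 °C would give 12.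

Step 4. Geometric control may be lost at the enolate stage, so that the enol ether forms mainly with the carboxyl trans to the alkyne. The fallback replaces kinetic trapping by later equilibration, sets out from 7 and returns at 9. The separated Z isomer, 2-(trimethylsilyl)ethyl (2Z)-3-(methoxymethoxy)-2-methyl-5-(trimethylsilyl)pent-2-en-4-ynoate F4, would be subjected to acetone-sensitised photoisomerisation (350 nm), which interconverts the isomers of such push–pull alkenes. 9 would be separated from the photostationary mixture and F4 recycled.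

Step 15. The enol lactone may be hydrolysed by the aqueous base, or transmetalation of the borane may be too slow. The fallback is a base-free organozinc coupling, sets out from 13 and returns at 30. Hydroboration with 9-BBN and oxidation with NaBO3 would give (5E)-5-[(2S)-5-hydroxy-2-methylpentylidene]-4-(methoxymethoxy)-3-methylfuran-2(5H)-one F5. Appel iodination (I2, PPh3, imidazole) would give (5E)-5-[(2S)-5-iodo-2-methylpentylidene]-4-(methoxymethoxy)-3-methylfuran-2(5H)-one F6. Zinc insertion (Zn, LiCl, THF) would give {(4S,5E)-5-[3-(methoxymethoxy)-4-methyl-5-oxofuran-2(5H)-ylidene]-4-methylpentyl}zinc iodide F7, which would be joined to 28 by Negishi coupling (PdCl2(dppf), THF).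

Further compounds
F1 | step 6 | ethyl (2Z)-3-iodobut-2-enoate | C/C(I)=C/C(=O)OCC
F2 | step 6 | ethyl (2Z)-4-[(2E)-3-(methoxymethoxy)-4-methyl-5-oxofuran-2(5H)-ylidene]-3-methylbut-2-enoate | CC1=C(OCOC)/C(=C\C(C)=C/C(=O)OCC)OC1=O
F3 | step 6 | ethyl (3S)-4-[(2E)-3-(methoxymethoxy)-4-methyl-5-oxofuran-2(5H)-ylidene]-3-methylbutanoate | CC1=C(OCOC)/C(=C\[C@@H](C)CC(=O)OCC)OC1=O
F4 | step 4 | 2-(trimethylsilyl)ethyl (2Z)-3-(methoxymethoxy)-2-methyl-5-(trimethylsilyl)pent-2-en-4-ynoate | C[Si](C)(C)CCOC(=O)/C(C)=C(\OCOC)C#C[Si](C)(C)C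
F5 | step 15 | (5E)-5-[(2S)-5-hydroxy-2-methylpentylidene]-4-(methoxymethoxy)-3-methylfuran-2(5H)-one | CC1=C(OCOC)/C(=C\[C@@H](C)CCCO)OC1=O
F6 | step 15 | (5E)-5-[(2S)-5-iodo-2-methylpentylidene]-4-(methoxymethoxy)-3-methylfuran-2(5H)-one | CC1=C(OCOC)/C(=C\[C@@H](C)CCCI)OC1=O
F7 | step 15 | {(4S,5E)-5-[3-(methoxymethoxy)-4-methyl-5-oxofuran-2(5H)-ylidene]-4-methylpentyl}zinc iodide | CC1=C(OCOC)/C(=C\[C@@H](C)CCC[Zn]I)OC1=O
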